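## Retrosynthetic overview

1. Target ⇐ global hydrogenolysis and acid epimerisation at C-2' of a benzyl-protected hexacycle whose dihydrofuran 2 comes from an enantioselective Rh-carbene C–H insertion.
2. Seven-membered ring ⇐ intramolecular 1,6-(vinylogous Michael) addition of ring B to a para-quinone methide unmasked from a 4-hydroxystilbene. It is closed before the second 3,5-dioxygenated aryl is installed, so only ring B can reach C-7.
3. Stilbene ⇐ Julia–Kocienski olefination of a ring-A aldehyde; dihydrofuran 1 ⇐ first C–H insertion with the antipodal catalyst.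
4. Both diaryl-diazomethane precursors ⇐ Br–Li exchange on a symmetric ring-A dibromide, addition to one aryl nitrile, and transimination of the ketimine with hydrazine.
5. Ring order: dihydrofuran 1 → seven-membered ring → dihydrofuran 2.

Labels: ring A = central benzene; ring B = the 3,5-dioxygenated ring that ends in the seven-membered ring; C-2/C-3 = dihydrofuran 1; C-7 (CH–aryl) and C-8 (CH2) = seven-ring bridge; C-2'/C-3' = dihydrofuran 2. The target is (2R,3R,7R,2'S,3'S); both dihydrofurans are trans.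
Abbreviations: Bn = benzyl; PBB = 4-(benzyloxy)benzyl; DBB = 2,4-bis(benzyloxy)benzyl; MOM = methoxymethyl; TBDPS = tert-butyldiphenylsilyl; PT = 1-phenyl-1H-tetrazol-5-yl; Rh2(PTAD)4 = dirhodium tetrakis[(1-adamantyl)(N-phthalimido)acetate], a divalent rhodium carboxylate dimer.

The enantiomer of Rh2(PTAD)4 is chosen for each insertion so that the (3R) product is formed in step 6 and the (3'S) product in step 20; a test run shows the sense.

## Route

Step 1
Reactants: 1 3,5-dihydroxybenzonitrile; 2 benzyl bromide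
Product: 3 3,5-bis(benzyloxy)benzonitrile
Conditions: BnBr (2.2 equiv), K2CO3, DMF, 60 °C
Reagents that add atoms: benzyl bromide BrCc1ccccc1
Why: Williamson etherification of both phenols.

Step 2
Reactants: 4 3,5-dihydroxybenzyl alcohol; 5 4-(benzyloxy)benzyl chloride
Product: 6 3,5-bis(PBB-oxy)benzyl alcohol
Conditions: 5 (2.1 equiv), K2CO3, KI (cat.), DMF, 60 °C
Reagents that add atoms: 4-(benzyloxy)benzyl chloride ClCc1ccc(OCc2ccccc2)cc1
Why: Williamson etherification; only the phenoxides form under carbonate, so the benzylic alcohol is untouched.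

Step 3
Reactants: 6; 7 N-bromosuccinimide
Product: 8 2,6-dibromo-3,5-bis(PBB-oxy)benzyl alcohol
Conditions: NBS (2.05 equiv), MeCN, 0 °C, dark
Reagents that add atoms: N-bromosuccinimide O=C1CCC(=O)N1Br
Why: electrophilic aromatic bromination at the two positions ortho/para to both ring-A oxygens, as in 3,5-dialkoxybenzyl systems; the doubly activated ring A reacts far faster than the mono-alkoxy rings.

Step 4
Reactants: 8; 9 tert-butyl(chloro)diphenylsilane
Product: 10 TBDPS ether of 8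
Conditions: TBDPSCl, imidazole, DMF, rt
Reagents that add atoms: tert-butyl(chloro)diphenylsilane CC(C)(C)[Si](Cl)(c1ccccc1)c1ccccc1
Why: silyl protection of the primary alcohol so that it survives organolithium chemistry and cannot trap the later carbene.

Step 5
Reactants: 10; 3 3,5-bis(benzyloxy)benzonitrile; 11 hydrazine hydrate
Product: 14 hydrazone of the hindered diaryl ketimine, via aryllithium 12 (not isolated), via N-H ketimine 13 (not isolated)
Conditions: n-BuLi (1.05 equiv), THF, −78 °C; 3, −78 to 0 °C; MeOH; then N2H4·H2O (10 equiv), AcOH (cat.), EtOH, 80 °C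
Reagents that add atoms: 3,5-bis(benzyloxy)benzonitrile N#Cc1cc(OCc2ccccc2)cc(OCc2ccccc2)c1; hydrazine NN
Why: mono Br–Li exchange on the symmetric dibromide, addition of the aryllithium to the nitrile and transimination of the N–H ketimine with hydrazine give the hydrazone without a condensation on a doubly ortho-substituted benzophenone.

Step 6
Reactants: 14
Product: 16 cis-dihydrobenzofuran (2S,3R) carrying Br, PBB-oxy and CH2OTBDPS on ring A, via diaryldiazomethane 15 (not isolated)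
Conditions: MnO2 (8 equiv), CH2Cl2, 0 °C; filter; Rh2(PTAD)4 (1 mol %, whichever enantiomer leads to the 3R series), MeCN, 0 °C
Reagents that add atoms: none
Why: hydrazone oxidation to the diaryldiazomethane and Rh-carbene (donor/donor) intramolecular 1,5 C–H insertion into the ortho O–CH2Ar group; the chiral carboxylate sets C-3 (R) and the insertion gives the cis (2S) ring, which is corrected in step 15.

Step 7
Reactants: 16
Product: 17 4-(hydroxymethyl) analogue of 16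
Conditions: TBAF, THF, 0 °C to rt
Reagents that add atoms: none
Why: fluoride-mediated desilylation.

Step 8
Reactants: 17
Product: 18 4-carbaldehyde analogue of 16
Conditions: Dess–Martin periodinane, CH2Cl2, rt
Reagents that add atoms: none
Why: Dess–Martin oxidation of the hindered benzylic alcohol to a non-enolisable aldehyde.

Step 9
Reactants: 19 2,4-dihydroxybenzaldehyde; 20 chloromethyl methyl ether
Product: 21 2-hydroxy-4-(methoxymethoxy)benzaldehyde
Conditions: MOMCl (1.05 equiv), K2CO3, acetone, 0 °C to rt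
Reagents that add atoms: chloromethyl methyl ether COCCl
Why: selective alkylation of the non-chelated 4-OH; the 2-OH is hydrogen-bonded to the aldehyde.

Step 10
Reactants: 21; 2 benzyl bromide
Product: 22 2-(benzyloxy)-4-(methoxymethoxy)benzaldehyde
Conditions: BnBr, K2CO3, DMF, 50 °C
Reagents that add atoms: benzyl bromide BrCc1ccccc1
Why: Williamson etherification of the remaining chelated phenol.

Step 11
Reactants: 22
Product: 23 2-(benzyloxy)-4-(methoxymethoxy)benzyl alcohol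
Conditions: NaBH4, MeOH/THF, 0 °C
Reagents that add atoms: none
Why: hydride reduction of the aldehyde.

Step 12
Reactants: 23; 24 1-phenyl-1H-tetrazole-5-thiol
Product: 25 PT sulfide of 23
Conditions: 24, PPh3, DIAD, THF, 0 °C to rt
Reagents that add atoms: 1-phenyl-1H-tetrazole-5-thiol Sc1nnnn1-c1ccccc1
Why: Mitsunobu thioetherification under neutral conditions, avoiding the unstable 2,4-dialkoxybenzyl halide.

Step 13
Reactants: 25; 26 hydrogen peroxide
Product: 27 PT sulfone of 23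
Conditions: 30% H2O2, (NH4)6Mo7O24·4H2O (10 mol %), EtOH, 0 °C to rt
Reagents that add atoms: hydrogen peroxide OO
Why: molybdate-catalysed oxidation of the sulfide to the sulfone.

Step 14
Reactants: 18; 27
Product: 28 (2S,3R) stilbene with the (E)-2-[2-(benzyloxy)-4-(MOM-oxy)phenyl]ethenyl group at C-4 of the benzofuran
Conditions: 27, KN(SiMe3)2 (1.0 equiv to 27), DME, −78 °C; then 18, −78 °C to rt
Reagents that add atoms: sulfone 27 COCOc1ccc(CS(=O)(=O)c2nnnn2-c2ccccc2)c(OCc2ccccc2)c1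
Why: Julia–Kocienski olefination with the pre-formed sulfonyl carbanion, so that no free strong base meets the aldehyde (C-3–H is lateral to it); the alkene geometry is irrelevant because step 15 protonates it.

Step 15
Reactants: 28
Product: 32 (2R,3R,7R) tetracyclic bromo diphenol, via stilbene diphenol 29 (not isolated), via para-quinone methide 30 (not isolated), via C-2 epimer 31 (not isolated)
Conditions: HCl (3 M in MeOH)/THF 1:1, 0.005 M, 50 °C
Reagents that add atoms: none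
Why: acidolysis of the MOM ether and the ring-A PBB ether (both fragments trapped by MeOH) frees the 4-hydroxystilbene, which tautomerises to the para-quinone methide; ring B adds to it in an intramolecular 1,6 (vinylogous Michael) fashion to close the seven-membered ring, C-7 (R, H-7 trans to H-3) is set by substrate control from C-3 as in the acid conversion of ε-viniferin into ampelopsin B, and the same acid epimerises C-2 to the trans ring by reversible benzylic C–O ionisation.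

Step 16
Reactants: 19 2,4-dihydroxybenzaldehyde; 2 benzyl bromide
Product: 33 2,4-bis(benzyloxy)benzaldehyde
Conditions: BnBr (2.2 equiv), K2CO3, DMF, 60 °C
Reagents that add atoms: benzyl bromide BrCc1ccccc1
Why: double Williamson etherification.

Step 17
Reactants: 33
Product: 34 2,4-bis(benzyloxy)benzyl alcohol
Conditions: NaBH4, MeOH/THF, 0 °C
Reagents that add atoms: none
Why: hydride reduction of the aldehyde.

Step 18
Reactants: 32; 34
Product: 35 bis(DBB) ether of 32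
Conditions: 34 (2.6 equiv), PPh3, DIAD, THF, 0 °C to rt
Reagents that add atoms: 2,4-bis(benzyloxy)benzyl alcohol OCc1ccc(OCc2ccccc2)cc1OCc1ccccc1
Why: double Mitsunobu etherification; the ring-A ether is the handle for dihydrofuran 2, and the ether on the C-7 aryl is a protecting group that leaves by hydrogenolysis in step 21.

Step 19
Reactants: 35; 3 3,5-bis(benzyloxy)benzonitrile; 11 hydrazine hydrate
Product: 38 hydrazone on ring A next to the DBB ether, via aryllithium 36 (not isolated), via N-H ketimine 37 (not isolated)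
Conditions: n-BuLi (1.1 equiv), THF, −78 °C; 3, −78 to 0 °C; MeOH; then N2H4·H2O, AcOH (cat.), EtOH, 80 °C
Reagents that add atoms: 3,5-bis(benzyloxy)benzonitrile N#Cc1cc(OCc2ccccc2)cc(OCc2ccccc2)c1; hydrazine NN
Why: Br–Li exchange (faster than any benzylic deprotonation at −78 °C), nitrile addition and hydrazine transimination, as in step 5.

Step 20
Reactants: 38
Product: 40 benzyl-protected hexacycle with cis dihydrofuran 2 (2R,3R,7R,2'R,3'S), via diaryldiazomethane 39 (not isolated)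
Conditions: MnO2 (8 equiv), CH2Cl2, 0 °C; filter; Rh2(PTAD)4 (1 mol %, the enantiomer that gives the 3'S product), MeCN, 0 °C
Reagents that add atoms: none
Why: second Rh-carbene 1,5 C–H insertion, into the α-oxygenated benzylic O–CH2 of the ring-A DBB ether; the catalyst, antipodal to that of step 6, sets C-3' (S), opposite in sense to C-3.

Step 21
Reactants: 40
Product: 42 target (2R,3R,7R,2'S,3'S), via nonaphenol C-2' epimer 41 (not isolated)
Conditions: H2 (1 atm), Pd/C, EtOAc/MeOH, rt; filter; HCl (1 M in MeOH), 40 °C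
Reagents that add atoms: none
Why: hydrogenolysis removes the ten O-benzyl groups and the DBB aryl ether faster than the hindered ring C–O bonds; acid then epimerises C-2' by reversible ring opening through the para-quinone methide to the more stable trans ring.

## Compound list

1 | 3,5-dihydroxybenzonitrile | N#Cc1cc(O)cc(O)c1 | starting material
2 | benzyl bromide | BrCc1ccccc1 | starting material
3 | 3,5-bis(benzyloxy)benzonitrile | N#Cc1cc(OCc2ccccc2)cc(OCc2ccccc2)c1 | intermediate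
4 | 3,5-dihydroxybenzyl alcohol | OCc1cc(O)cc(O)c1 | starting material
5 | 4-(benzyloxy)benzyl chloride | ClCc1ccc(OCc2ccccc2)cc1 | starting material
6 | 3,5-bis{[4-(benzyloxy)benzyl]oxy}benzyl alcohol | OCc1cc(OCc2ccc(OCc3ccccc3)cc2)cc(OCc2ccc(OCc3ccccc3)cc2)c1 | intermediate
7 | N-bromosuccinimide | O=C1CCC(=O)N1Br | starting material
8 | 2,6-dibromo-3,5-bis{[4-(benzyloxy)benzyl]oxy}benzyl alcohol | OCc1c(Br)c(OCc2ccc(OCc3ccccc3)cc2)cc(OCc2ccc(OCc3ccccc3)cc2)c1Br | intermediate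
9 | tert-butyl(chloro)diphenylsilane | CC(C)(C)[Si](Cl)(c1ccccc1)c1ccccc1 | starting material
10 | tert-butyldiphenylsilyl ether of 8 | CC(C)(C)[Si](OCc1c(Br)c(OCc2ccc(OCc3ccccc3)cc2)cc(OCc2ccc(OCc3ccccc3)cc2)c1Br)(c1ccccc1)c1ccccc1 | intermediate
11 | hydrazine (used as hydrate) | NN | starting material
12 | aryllithium: 10 with Li in place of one Br | [Li]c1c(OCc2ccc(OCc3ccccc3)cc2)cc(OCc2ccc(OCc3ccccc3)cc2)c(Br)c1CO[Si](c1ccccc1)(c1ccccc1)C(C)(C)C | intermediate
13 | N-H ketimine: [3,5-bis(benzyloxy)phenyl]{3-bromo-4,6-bis(PBB-oxy)-2-[(TBDPS-oxy)methyl]phenyl}methanimine | N=C(c1cc(OCc2ccccc2)cc(OCc2ccccc2)c1)c1c(OCc2ccc(OCc3ccccc3)cc2)cc(OCc2ccc(OCc3ccccc3)cc2)c(Br)c1CO[Si](c1ccccc1)(c1ccccc1)C(C)(C)C | intermediate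
14 | hydrazone corresponding to 13 (C=N–NH2) | NN=C(c1cc(OCc2ccccc2)cc(OCc2ccccc2)c1)c1c(OCc2ccc(OCc3ccccc3)cc2)cc(OCc2ccc(OCc3ccccc3)cc2)c(Br)c1CO[Si](c1ccccc1)(c1ccccc1)C(C)(C)C | intermediate
15 | diaryldiazomethane corresponding to 14 | [N-]=[N+]=C(c1cc(OCc2ccccc2)cc(OCc2ccccc2)c1)c1c(OCc2ccc(OCc3ccccc3)cc2)cc(OCc2ccc(OCc3ccccc3)cc2)c(Br)c1CO[Si](c1ccccc1)(c1ccccc1)C(C)(C)C | intermediate
16 | (2S,3R)-3-[3,5-bis(benzyloxy)phenyl]-2-[4-(benzyloxy)phenyl]-5-bromo-6-(PBB-oxy)-4-[(TBDPS-oxy)methyl]-2,3-dihydro-1-benzofuran (cis) | C(c1ccccc1)Oc1ccc(cc1)[C@H]1Oc2cc(OCc3ccc(OCc4ccccc4)cc3)c(Br)c(CO[Si](c3ccccc3)(c3ccccc3)C(C)(C)C)c2[C@H]1c1cc(OCc2ccccc2)cc(OCc2ccccc2)c1 | intermediate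
17 | 4-(hydroxymethyl) analogue of 16, (2S,3R) | C(c1ccccc1)Oc1ccc(cc1)[C@H]1Oc2cc(OCc3ccc(OCc4ccccc4)cc3)c(Br)c(CO)c2[C@H]1c1cc(OCc2ccccc2)cc(OCc2ccccc2)c1 | intermediate
18 | 4-carbaldehyde analogue of 16, (2S,3R) | C(c1ccccc1)Oc1ccc(cc1)[C@H]1Oc2cc(OCc3ccc(OCc4ccccc4)cc3)c(Br)c(C=O)c2[C@H]1c1cc(OCc2ccccc2)cc(OCc2ccccc2)c1 | intermediate
19 | 2,4-dihydroxybenzaldehyde | O=Cc1ccc(O)cc1O | starting material
20 | chloromethyl methyl ether | COCCl | starting material
21 | 2-hydroxy-4-(methoxymethoxy)benzaldehyde | O=Cc1ccc(OCOC)cc1O | intermediate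
22 | 2-(benzyloxy)-4-(methoxymethoxy)benzaldehyde | O=Cc1ccc(OCOC)cc1OCc1ccccc1 | intermediate
23 | 2-(benzyloxy)-4-(methoxymethoxy)benzyl alcohol | OCc1ccc(OCOC)cc1OCc1ccccc1 | intermediate
24 | 1-phenyl-1H-tetrazole-5-thiol | Sc1nnnn1-c1ccccc1 | starting material
25 | 5-{[2-(benzyloxy)-4-(methoxymethoxy)benzyl]sulfanyl}-1-phenyl-1H-tetrazole | COCOc1ccc(CSc2nnnn2-c2ccccc2)c(OCc2ccccc2)c1 | intermediate
26 | hydrogen peroxide | OO | starting material
27 | 5-{[2-(benzyloxy)-4-(methoxymethoxy)benzyl]sulfonyl}-1-phenyl-1H-tetrazole | COCOc1ccc(CS(=O)(=O)c2nnnn2-c2ccccc2)c(OCc2ccccc2)c1 | intermediate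
28 | (2S,3R) stilbene: 16 with (E)-2-[2-(benzyloxy)-4-(methoxymethoxy)phenyl]ethenyl at C-4 in place of CH2OTBDPS | C(c1ccccc1)Oc1ccc(cc1)[C@H]1Oc2cc(OCc3ccc(OCc4ccccc4)cc3)c(Br)c(/C=C/c3ccc(OCOC)cc3OCc3ccccc3)c2[C@H]1c1cc(OCc2ccccc2)cc(OCc2ccccc2)c1 | intermediate
29 | (2S,3R) stilbene diphenol: 28 with ring-A OH and aryl 4-OH free | C(c1ccccc1)Oc1ccc(cc1)[C@H]1Oc2cc(O)c(Br)c(/C=C/c3ccc(O)cc3OCc3ccccc3)c2[C@H]1c1cc(OCc2ccccc2)cc(OCc2ccccc2)c1 | intermediate
30 | para-quinone methide tautomer of 29 (C-8 is CH2, C-7 is the methide carbon) | C(c1ccccc1)Oc1ccc(cc1)[C@H]1Oc2cc(O)c(Br)c(CC=C3C=CC(=O)C=C3OCc3ccccc3)c2[C@H]1c1cc(OCc2ccccc2)cc(OCc2ccccc2)c1 | intermediate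
31 | (2S,3R,7R) C-2 epimer of 32 | C(c1ccccc1)Oc1ccc(cc1)[C@H]1Oc2cc(O)c(Br)c3c2[C@H]1c1cc(OCc2ccccc2)cc(OCc2ccccc2)c1[C@@H](c1ccc(O)cc1OCc1ccccc1)C3 | intermediate
32 | (2R,3R,7R) tetracycle: trans dihydrofuran 1 [C-2: 4-(benzyloxy)phenyl] fused to ring A; ring B [two OBn] bonded to C-3 and C-7; C-7: 2-(benzyloxy)-4-hydroxyphenyl; ring A: Br next to C-8 and OH beside it | C(c1ccccc1)Oc1ccc(cc1)[C@@H]1Oc2cc(O)c(Br)c3c2[C@H]1c1cc(OCc2ccccc2)cc(OCc2ccccc2)c1[C@@H](c1ccc(O)cc1OCc1ccccc1)C3 | intermediate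
33 | 2,4-bis(benzyloxy)benzaldehyde | O=Cc1ccc(OCc2ccccc2)cc1OCc1ccccc1 | intermediate
34 | 2,4-bis(benzyloxy)benzyl alcohol | OCc1ccc(OCc2ccccc2)cc1OCc1ccccc1 | intermediate
35 | (2R,3R,7R) bis(DBB) ether of 32 (both phenols etherified) | C(c1ccccc1)Oc1ccc(cc1)[C@@H]1Oc2cc(OCc3ccc(OCc4ccccc4)cc3OCc3ccccc3)c(Br)c3c2[C@H]1c1cc(OCc2ccccc2)cc(OCc2ccccc2)c1[C@@H](c1ccc(OCc2ccc(OCc4ccccc4)cc2OCc2ccccc2)cc1OCc1ccccc1)C3 | intermediate
36 | aryllithium: 35 with Li in place of Br | C(c1ccccc1)Oc1ccc(cc1)[C@@H]1Oc2cc(OCc3ccc(OCc4ccccc4)cc3OCc3ccccc3)c([Li])c3c2[C@H]1c1cc(OCc2ccccc2)cc(OCc2ccccc2)c1[C@@H](c1ccc(OCc2ccc(OCc4ccccc4)cc2OCc2ccccc2)cc1OCc1ccccc1)C3 | intermediate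
37 | N-H ketimine: 35 with C(=NH)[3,5-bis(benzyloxy)phenyl] in place of Br | C(c1ccccc1)Oc1ccc(cc1)[C@@H]1Oc2cc(OCc3ccc(OCc4ccccc4)cc3OCc3ccccc3)c(C(=N)c3cc(OCc4ccccc4)cc(OCc4ccccc4)c3)c3c2[C@H]1c1cc(OCc2ccccc2)cc(OCc2ccccc2)c1[C@@H](c1ccc(OCc2ccc(OCc4ccccc4)cc2OCc2ccccc2)cc1OCc1ccccc1)C3 | intermediate
38 | hydrazone corresponding to 37 | C(c1ccccc1)Oc1ccc(cc1)[C@@H]1Oc2cc(OCc3ccc(OCc4ccccc4)cc3OCc3ccccc3)c(C(=NN)c3cc(OCc4ccccc4)cc(OCc4ccccc4)c3)c3c2[C@H]1c1cc(OCc2ccccc2)cc(OCc2ccccc2)c1[C@@H](c1ccc(OCc2ccc(OCc4ccccc4)cc2OCc2ccccc2)cc1OCc1ccccc1)C3 | intermediate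
39 | diaryldiazomethane corresponding to 38 | C(c1ccccc1)Oc1ccc(cc1)[C@@H]1Oc2cc(OCc3ccc(OCc4ccccc4)cc3OCc3ccccc3)c(C(=[N+]=[N-])c3cc(OCc4ccccc4)cc(OCc4ccccc4)c3)c3c2[C@H]1c1cc(OCc2ccccc2)cc(OCc2ccccc2)c1[C@@H](c1ccc(OCc2ccc(OCc4ccccc4)cc2OCc2ccccc2)cc1OCc1ccccc1)C3 | intermediate
40 | (2R,3R,7R,2'R,3'S) benzyl-protected hexacycle: cis dihydrofuran 2 with C-2' 2,4-bis(benzyloxy)phenyl and C-3' 3,5-bis(benzyloxy)phenyl; DBB ether on the C-7 aryl | C(c1ccccc1)Oc1ccc(cc1)[C@@H]1Oc2cc3c(c4c2[C@H]1c1cc(OCc2ccccc2)cc(OCc2ccccc2)c1[C@@H](c1ccc(OCc2ccc(OCc5ccccc5)cc2OCc2ccccc2)cc1OCc1ccccc1)C4)[C@H](c1cc(OCc2ccccc2)cc(OCc2ccccc2)c1)[C@H](c1ccc(OCc2ccccc2)cc1OCc1ccccc1)O3 | intermediate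
41 | (2R,3R,7R,2'R,3'S) nonaphenol, C-2' epimer of the target | Oc1ccc(cc1)[C@@H]1Oc2cc3c(c4c2[C@H]1c1cc(O)cc(O)c1[C@@H](c1ccc(O)cc1O)C4)[C@H](c1cc(O)cc(O)c1)[C@H](c1ccc(O)cc1O)O3 | intermediate
42 | CNP0283541.1, (2R,3R,7R,2'S,3'S) | Oc1ccc([C@@H]2Oc3cc4c(c5c3[C@H]2c2cc(O)cc(O)c2[C@@H](c2ccc(O)cc2O)C5)[C@H](c2cc(O)cc(O)c2)[C@@H](c2ccc(O)cc2O)O4)cc1 | target

## Step count and risks

Total steps: 21. Longest linear sequence: 13 (steps 2–8, 14, 15, 18–21, from 3,5-dihydroxybenzyl alcohol).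

Most likely to fail:

Step 5 (and its twin, step 19): transimination of a doubly ortho-substituted N–H ketimine may stall. The fallback sets out from 10 and comes back at 14. Compound 10 is lithiated as before but acylated with commercial methyl 3,5-bis(benzyloxy)benzoate to give the diaryl ketone F1. Lawesson's reagent (toluene, 90 °C) converts it into the thioketone F2, whose C=S reacts with hydrazine hydrate at rt to give 14 with loss of H2S.

Step 15: the liberated PBB cation or intermolecular alkylation may compete with ring closure, or C-7 may form unselectively. The fallback sets out from 17 and comes back at 32. Appel bromination (CBr4, PPh3) gives the benzylic bromide F3. SmI2-mediated Barbier coupling with aldehyde 22 gives the homobenzylic alcohol F4. Bi(OTf)3 (5 mol %, MeCN, −20 °C) ionises only this doubly oxygen-activated carbinol and closes the seven-membered ring by Friedel–Crafts alkylation with all protecting groups intact, giving the protected tetracycle F5. HCl/MeOH then removes the MOM and ring-A PBB groups and epimerises C-2 to give 32.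

Step 20: the carbene sits between an ether and the seven-ring CH2, and 1,5-insertion into the tertiary C-7–H could compete. The fallback sets out from 32 and comes back at 42. n-BuLi (3.3 equiv, two phenoxides plus Br–Li exchange) and 3,5-bis(benzyloxy)benzaldehyde give the ortho-hydroxybenzhydrol F6. With Cs2CO3, F6 loses water to the ortho-quinone methide, which is trapped by the ylide of the chiral sulfonium salt F7 (from alcohol 34, trans-2,5-dimethylthiolane of the appropriate handedness and HBF4·OEt2). This formal [4+1] annulation gives the trans-fused hexacycle F8 directly under reagent control (with the face chosen by the sulfide enantiomer). Hydrogenolysis (H2, Pd/C) then gives 42.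

## Further compounds

F1 | step 5 | [3,5-bis(benzyloxy)phenyl]{3-bromo-4,6-bis(PBB-oxy)-2-[(TBDPS-oxy)methyl]phenyl}methanone | O=C(c1cc(OCc2ccccc2)cc(OCc2ccccc2)c1)c1c(OCc2ccc(OCc3ccccc3)cc2)cc(OCc2ccc(OCc3ccccc3)cc2)c(Br)c1CO[Si](c1ccccc1)(c1ccccc1)C(C)(C)C
F2 | step 5 | thioketone corresponding to F1 | S=C(c1cc(OCc2ccccc2)cc(OCc2ccccc2)c1)c1c(OCc2ccc(OCc3ccccc3)cc2)cc(OCc2ccc(OCc3ccccc3)cc2)c(Br)c1CO[Si](c1ccccc1)(c1ccccc1)C(C)(C)C
F3 | step 15 | (2S,3R) 4-(bromomethyl) analogue of 17 | C(c1ccccc1)Oc1ccc(cc1)[C@H]1Oc2cc(OCc3ccc(OCc4ccccc4)cc3)c(Br)c(CBr)c2[C@H]1c1cc(OCc2ccccc2)cc(OCc2ccccc2)c1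
F4 | step 15 | (2S,3R) homobenzylic alcohol: 4-{2-[2-(benzyloxy)-4-(methoxymethoxy)phenyl]-2-hydroxyethyl} analogue of 17 (carbinol epimers) | C(c1ccccc1)Oc1ccc(cc1)[C@H]1Oc2cc(OCc3ccc(OCc4ccccc4)cc3)c(Br)c(CC(O)c3ccc(OCOC)cc3OCc3ccccc3)c2[C@H]1c1cc(OCc2ccccc2)cc(OCc2ccccc2)c1
F5 | step 15 | (2S,3R,7R) protected tetracycle: 31 with ring-A PBB ether and aryl 4-OMOM in place of the two OH | C(c1ccccc1)Oc1ccc(cc1)[C@H]1Oc2cc(OCc3ccc(OCc4ccccc4)cc3)c(Br)c3c2[C@H]1c1cc(OCc2ccccc2)cc(OCc2ccccc2)c1[C@@H](c1ccc(OCOC)cc1OCc1ccccc1)C3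
F6 | step 20 | (2R,3R,7R) ortho-hydroxybenzhydrol: 32 with CH(OH)[3,5-bis(benzyloxy)phenyl] in place of Br (carbinol epimers) | C(c1ccccc1)Oc1ccc(cc1)[C@@H]1Oc2cc(O)c(C(O)c3cc(OCc4ccccc4)cc(OCc4ccccc4)c3)c3c2[C@H]1c1cc(OCc2ccccc2)cc(OCc2ccccc2)c1[C@@H](c1ccc(O)cc1OCc1ccccc1)C3
F7 | step 20 | 1-[2,4-bis(benzyloxy)benzyl]-trans-2,5-dimethylthiolanium tetrafluoroborate (one enantiomer; the SMILES omits its stereocentres) | CC1CCC(C)[S+]1Cc1ccc(OCc2ccccc2)cc1OCc1ccccc1.F[B-](F)(F)F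
F8 | step 20 | (2R,3R,7R,2'S,3'S) hexacycle with trans dihydrofuran 2, benzyl ethers as in 40 but free 4-OH on the C-7 aryl | C(c1ccccc1)Oc1ccc(cc1)[C@@H]1Oc2cc3c(c4c2[C@H]1c1cc(OCc2ccccc2)cc(OCc2ccccc2)c1[C@@H](c1ccc(O)cc1OCc1ccccc1)C4)[C@H](c1cc(OCc2ccccc2)cc(OCc2ccccc2)c1)[C@@H](c1ccc(OCc2ccccc2)cc1OCc1ccccc1)O3
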